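**Retrosynthetic overview**

Rings: A = trioxygenated ring; B = para-phenylene; C = the ring with the lone OH (C1 bridge carbon, C2 ether carbon, C3 C–OH); D = ortho-phenylene. All four are bought; only the 17-membered macrocycle is built.
Target ⇐ 15 (BBr3) ⇐ 13 (Dakin-type oxidation) ⇐ 12 (DIBAL-H) ⇐ seco phenol 11 by intramolecular SNAr: the ring D phenoxide oxygen attacks C2–F of ring C and closes the macrocycle.
Enabling feature: C2 of ring C lies next to C3, which carries an OH in the target. C3 can therefore carry a nitrile during ring closure, which activates C2–F and is afterwards cut down to that OH (C≡N → CHO → O-formate → OH).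
11 ⇐ bis-stilbene 10 by one hydrogenation (two C=C, one O-benzyl) ⇐ HWE (B–C bridge) of aldehyde 6 with phosphonate 9 ⇐ SNAr of phenol 4 with 4-fluorobenzaldehyde (A–O–B ether) ⇐ Wittig (A–D bridge).
Order of ring formation: the macrocycle only, closed last among the skeletal bonds at its most hindered diaryl ether.

Key step: step 8

Remark: the target has no stereocentre. The Wittig step gives both alkene isomers of 4; they are carried together through 6 and 10 because step 7 removes the double bonds, and the E isomers are drawn.

**Route**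

Step 1
Reactants: 1 [2-(benzyloxy)phenyl]methanol
Product: 2 [2-(benzyloxy)benzyl]triphenylphosphonium bromide
Conditions: Ph3P·HBr, MeCN, reflux
Reagents that add atoms: triphenylphosphine hydrobromide [Br-].c1ccc(cc1)[PH+](c1ccccc1)c1ccccc1
Why: Direct conversion of a benzylic alcohol into its phosphonium salt (displacement of the protonated OH by PPh3), which the ortho-alkoxy group favours.

Step 2
Reactants: 2 [2-(benzyloxy)benzyl]triphenylphosphonium bromide; 3 3-hydroxy-4,5-dimethoxybenzaldehyde
Product: 4 5-{2-[2-(benzyloxy)phenyl]ethenyl}-2,3-dimethoxyphenol (E/Z mixture, E drawn)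
Conditions: KOtBu (2.2 equiv), THF, 0 °C to rt; 1 M HCl work-up
Reagents that add atoms: none
Why: Wittig olefination of the aldehyde (present as its phenoxide) with the semi-stabilised benzylic ylide builds the ring A–ring D two-carbon bridge, and the alkene geometry does not matter because step 7 saturates it.

Step 3
Reactants: 4 5-{2-[2-(benzyloxy)phenyl]ethenyl}-2,3-dimethoxyphenol; 5 4-fluorobenzaldehyde
Product: 6 4-(5-{2-[2-(benzyloxy)phenyl]ethenyl}-2,3-dimethoxyphenoxy)benzaldehyde
Conditions: K2CO3, DMF, 120 °C
Reagents that add atoms: none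
Why: SNAr of the phenoxide on 4-fluorobenzaldehyde, whose para formyl group activates the fluoride and then becomes a carbon of the ring B–ring C bridge; only the ring A phenol is free, since the ring D oxygen is benzylated.

Step 4
Reactants: 7 2-fluoro-3-methylbenzonitrile
Product: 8 3-(bromomethyl)-2-fluorobenzonitrile
Conditions: NBS (0.95 equiv), AIBN (cat.), PhCF3, 80 °C
Reagents that add atoms: N-bromosuccinimide O=C1CCC(=O)N1Br
Why: Wohl–Ziegler radical bromination at the only benzylic position, with a slight deficit of NBS to limit dibromination.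

Step 5
Reactants: 8 3-(bromomethyl)-2-fluorobenzonitrile
Product: 9 diethyl (3-cyano-2-fluorobenzyl)phosphonate
Conditions: P(OEt)3, neat, 120 °C
Reagents that add atoms: triethyl phosphite CCOP(OCC)OCC
Why: Michaelis–Arbuzov reaction of a reactive benzylic bromide; the aryl fluoride and the nitrile are inert to the neutral phosphite.

Step 6
Reactants: 6 4-(5-{2-[2-(benzyloxy)phenyl]ethenyl}-2,3-dimethoxyphenoxy)benzaldehyde; 9 diethyl (3-cyano-2-fluorobenzyl)phosphonate
Product: 10 3-{(E)-2-[4-(5-{2-[2-(benzyloxy)phenyl]ethenyl}-2,3-dimethoxyphenoxy)phenyl]ethenyl}-2-fluorobenzonitrile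
Conditions: NaHMDS (1.1 equiv) added last to 6 + 9, THF, −78 to 0 °C
Reagents that add atoms: none
Why: Horner–Wadsworth–Emmons olefination with the benzylic phosphonate anion should give the E-stilbene, and adding the base last at low temperature lets carbonyl addition outrun attack of the anion on the cyano-activated C–F bond.

Step 7
Reactants: 10 3-{(E)-2-[4-(5-{2-[2-(benzyloxy)phenyl]ethenyl}-2,3-dimethoxyphenoxy)phenyl]ethenyl}-2-fluorobenzonitrile
Product: 11 2-fluoro-3-[2-(4-{5-[2-(2-hydroxyphenyl)ethyl]-2,3-dimethoxyphenoxy}phenyl)ethyl]benzonitrile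
Conditions: H2 (1 atm), 10% Pd/C, EtOAc, rt
Reagents that add atoms: none
Why: Heterogeneous catalytic hydrogenation should saturate both stilbene double bonds and cleave the benzyl ether by hydrogenolysis in one operation, setting free the ring D phenol, while the aryl fluoride, the nitrile (neutral aprotic solvent) and the methyl and diaryl ethers stay intact.

Step 8
Reactants: 11 2-fluoro-3-[2-(4-{5-[2-(2-hydroxyphenyl)ethyl]-2,3-dimethoxyphenoxy}phenyl)ethyl]benzonitrile
Product: 12 macrocyclic nitrile (target skeleton with both ring A hydroxyls as methyl ethers and C≡N in place of the ring C OH)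
Conditions: Cs2CO3 (3 equiv), DMSO, 90 °C, 11 added by syringe pump to a final 3 mM
Reagents that add atoms: none
Why: The caesium phenoxide of ring D adds to C2 of ring C to give a Meisenheimer complex whose charge is taken up by the ortho nitrile at C3, and loss of fluoride gives the diaryl ether (addition–elimination, SNAr). The closest known reaction type is the SNAr macrocyclisation of a phenoxide onto an ortho-activated aryl fluoride, the standard closure of macrocyclic diaryl ethers, together with the intermolecular etherification of 2-fluorobenzonitriles by phenoxides. The 17-membered ring is closed by C–O bond formation in an end-to-end macrocyclisation under pseudo-high dilution, with the two saturated ethano bridges and the existing ring A–ring B ether leaving the chain free to fold. No stereocentre is formed. The step needs site selectivity and ring closure in preference to oligomerisation: substitution can only be ipso at C2, the one activated carbon with a leaving group; the ring D OH is the only acidic nucleophile in 11; the nitrile survives carbonate and phenoxide over long reaction times, which is why it is preferred to a formyl or nitro group; and slow addition keeps the concentration of open-chain phenoxide low.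

Step 9
Reactants: 12 macrocyclic nitrile
Product: 13 macrocyclic aldehyde (CHO at C3 of ring C)
Conditions: DIBAL-H (1.5 equiv), CH2Cl2, −78 to 0 °C; then 1 M HCl, rt
Reagents that add atoms: water O
Why: Partial reduction of a nitrile: DIBAL-H adds once to give an N-aluminio aldimine that is stable in the cold and is hydrolysed to the aldehyde on acidic work-up, with no other reducible group present.

Step 10
Reactants: 13 macrocyclic aldehyde
Product: 15 macrocyclic phenol (ring A di-O-methyl ether of the target), via macrocyclic aryl formate 14 (not isolated)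
Conditions: mCPBA (1.3 equiv), CH2Cl2, 0 °C to rt; then K2CO3 (cat.), MeOH, rt
Reagents that add atoms: meta-chloroperoxybenzoic acid O=C(OO)c1cccc(Cl)c1
Why: Baeyer–Villiger (Dakin-type) oxidation: in the Criegee adduct the electron-rich ortho-aryloxy aryl group should migrate in preference to hydride to give the aryl formate, which methanolysis cleaves to the C3 phenol, so the carbon that activated the ring closure is excised.

Step 11
Reactants: 15 macrocyclic phenol
Product: 16 target, CNP0290892.0
Conditions: BBr3 (6 equiv), CH2Cl2, −78 °C to rt; then H2O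
Reagents that add atoms: none
Why: Lewis-acid ether cleavage with BBr3 removes both methyl ethers of ring A through aryloxyboron intermediates that hydrolyse on work-up, whereas diaryl ether bonds are not cleaved under these conditions.

**Compound list**

1 | [2-(benzyloxy)phenyl]methanol | OCc1ccccc1OCc1ccccc1 | starting material
2 | [2-(benzyloxy)benzyl]triphenylphosphonium bromide | [Br-].c1ccc(COc2ccccc2C[P+](c2ccccc2)(c2ccccc2)c2ccccc2)cc1 | intermediate
3 | 3-hydroxy-4,5-dimethoxybenzaldehyde | COc1cc(C=O)cc(O)c1OC | starting material
4 | 5-{2-[2-(benzyloxy)phenyl]ethenyl}-2,3-dimethoxyphenol (E/Z mixture, E drawn) | COc1cc(/C=C/c2ccccc2OCc2ccccc2)cc(O)c1OC | intermediate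
5 | 4-fluorobenzaldehyde | O=Cc1ccc(F)cc1 | starting material
6 | 4-(5-{2-[2-(benzyloxy)phenyl]ethenyl}-2,3-dimethoxyphenoxy)benzaldehyde (E/Z mixture, E drawn) | COc1cc(/C=C/c2ccccc2OCc2ccccc2)cc(Oc2ccc(C=O)cc2)c1OC | intermediate
7 | 2-fluoro-3-methylbenzonitrile | Cc1cccc(C#N)c1F | starting material
8 | 3-(bromomethyl)-2-fluorobenzonitrile | N#Cc1cccc(CBr)c1F | intermediate
9 | diethyl (3-cyano-2-fluorobenzyl)phosphonate | CCOP(=O)(Cc1cccc(C#N)c1F)OCC | intermediate
10 | 3-{(E)-2-[4-(5-{2-[2-(benzyloxy)phenyl]ethenyl}-2,3-dimethoxyphenoxy)phenyl]ethenyl}-2-fluorobenzonitrile (ring A–ring D alkene E/Z, E drawn) | COc1cc(/C=C/c2ccccc2OCc2ccccc2)cc(Oc2ccc(/C=C/c3cccc(C#N)c3F)cc2)c1OC | intermediate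
11 | 2-fluoro-3-[2-(4-{5-[2-(2-hydroxyphenyl)ethyl]-2,3-dimethoxyphenoxy}phenyl)ethyl]benzonitrile | COc1cc(CCc2ccccc2O)cc(Oc2ccc(CCc3cccc(C#N)c3F)cc2)c1OC | intermediate
12 | macrocyclic nitrile (ring A dimethoxy, C≡N at C3 of ring C) | COc1cc2cc(c1OC)Oc1ccc(cc1)CCc1cccc(C#N)c1Oc1ccccc1CC2 | intermediate
13 | macrocyclic aldehyde (CHO at C3 of ring C) | COc1cc2cc(c1OC)Oc1ccc(cc1)CCc1cccc(C=O)c1Oc1ccccc1CC2 | intermediate
14 | macrocyclic aryl formate (OCHO at C3 of ring C) | COc1cc2cc(c1OC)Oc1ccc(cc1)CCc1cccc(OC=O)c1Oc1ccccc1CC2 | intermediate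
15 | macrocyclic phenol (ring A di-O-methyl ether of the target) | COc1cc2cc(c1OC)Oc1ccc(cc1)CCc1cccc(O)c1Oc1ccccc1CC2 | intermediate
16 | CNP0290892.0 | Oc1cc2cc(c1O)Oc1ccc(cc1)CCc1cccc(O)c1Oc1ccccc1CC2 | target

**Totals**

Total step count: 11. Longest linear sequence: 9 steps (1 → 2 → 4 → 6 → 10 → 11 → 12 → 13 → 15 → 16).

**Steps most likely to fail**

Step 8. What may go wrong: addition of the phenoxide to the doubly ortho-substituted C2 is slow, so intermolecular etherification to linear and cyclic oligomers overtakes ring closure. Fallback: form the hindered ring D–O–ring C ether between two molecules at high concentration and close the ring instead at the ring B–ring C bridge by an intramolecular Horner–Wadsworth–Emmons olefination, a known closure for macrocyclic stilbenes. It sets out from 6 and comes back at 12. Hydrogenation of 6 (H2, Pd/C, EtOAc, stopped once the alkene and the benzyl ether are consumed) should give 4-{5-[2-(2-hydroxyphenyl)ethyl]-2,3-dimethoxyphenoxy}benzaldehyde F1. SNAr of F1 with phosphonate 9 (K2CO3, DMF, 80 °C, 0.3 M; carbonate is too weak to start the olefination) should give the phosphonate aldehyde F2. NaH in THF under high dilution should close the ring to the macrocyclic stilbene nitrile F3, and hydrogenation (H2, Pd/C, EtOAc) then gives 12.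

Step 10. What may go wrong: migration of hydride instead of the aryl group in the Criegee adduct, which leads to the carboxylic acid. Fallback: insert the oxygen at a methyl ketone, where only aryl or methyl can migrate. It sets out from 12 and comes back at 15. MeMgBr (THF, 0 °C to rt, then aq. HCl) should convert 12 into the macrocyclic methyl ketone F4. Baeyer–Villiger oxidation (mCPBA, Na2HPO4, CH2Cl2) should give the macrocyclic aryl acetate F5, and K2CO3 in MeOH gives 15.

Step 6. What may go wrong: the phosphonate carbanion or the amide base attacks the cyano-activated C–F carbon faster than the anion adds to the aldehyde, which consumes the fluoride needed in step 8. Fallback: build the ring B–ring C bridge without a carbanion, through an alkyne. It sets out from 6 and comes back at 11. Seyferth–Gilbert homologation of 6 with the Ohira–Bestmann reagent (K2CO3, MeOH) should give 1-(benzyloxy)-2-{2-[3-(4-ethynylphenoxy)-4,5-dimethoxyphenyl]ethenyl}benzene F6. Sonogashira coupling with commercial 3-bromo-2-fluorobenzonitrile (Pd(PPh3)2Cl2, CuI, Et3N, THF, 50 °C) should give the diarylalkyne F7. Hydrogenation as in step 7 then saturates alkyne and alkene and removes the benzyl group to give 11.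

Further compounds
F1 | step 8 | 4-{5-[2-(2-hydroxyphenyl)ethyl]-2,3-dimethoxyphenoxy}benzaldehyde | COc1cc(CCc2ccccc2O)cc(Oc2ccc(C=O)cc2)c1OC
F2 | step 8 | diethyl [3-cyano-2-(2-{2-[3-(4-formylphenoxy)-4,5-dimethoxyphenyl]ethyl}phenoxy)benzyl]phosphonate | CCOP(=O)(Cc1cccc(C#N)c1Oc1ccccc1CCc1cc(OC)c(OC)c(Oc2ccc(C=O)cc2)c1)OCC
F3 | step 8 | macrocyclic (E)-stilbene nitrile (12 with a C=C in the ring B–ring C bridge) | COc1cc2cc(c1OC)Oc1ccc(cc1)/C=C/c1cccc(C#N)c1Oc1ccccc1CC2
F4 | step 10 | macrocyclic methyl ketone (acetyl at C3 of ring C) | COc1cc2cc(c1OC)Oc1ccc(cc1)CCc1cccc(C(C)=O)c1Oc1ccccc1CC2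
F5 | step 10 | macrocyclic aryl acetate (OAc at C3 of ring C) | COc1cc2cc(c1OC)Oc1ccc(cc1)CCc1cccc(OC(C)=O)c1Oc1ccccc1CC2
F6 | step 6 | 1-(benzyloxy)-2-{2-[3-(4-ethynylphenoxy)-4,5-dimethoxyphenyl]ethenyl}benzene | COc1cc(/C=C/c2ccccc2OCc2ccccc2)cc(Oc2ccc(C#C)cc2)c1OC
F7 | step 6 | 3-{[4-(5-{2-[2-(benzyloxy)phenyl]ethenyl}-2,3-dimethoxyphenoxy)phenyl]ethynyl}-2-fluorobenzonitrile | COc1cc(/C=C/c2ccccc2OCc2ccccc2)cc(Oc2ccc(C#Cc3cccc(C#N)c3F)cc2)c1OC
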